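Readings and results stem from a simulated flask from invented constants, and the scatter is random.

Treat the reaction as lags in series and rank them by time constant.

| setting | birch | flask |
|---|---|---|
| starting material | 0.80 M | 0.80 M |
| partner | 2.2 equiv | 1.10 equiv |
| free catalyst | 0.5 mol% | 0.5 mol% |
| second catalyst | 0.1 mol% | 0.1 mol% |
| remark | run made earlier |  |
| time |  | 3.0 d |

- birch (time / h: target / %, isomer of the product / %): 1.33: 28.1, 21.6; 4.00: 16.0, 66.6; 8.00: 10.3, 85.8; 12.0: 9.2, 89.3; 15.0: 9.8, 90.0; 20.0: 8.5, 90.8

(readings scatter by 1 percentage point)

- share of target in target plus isomer of the product at 8.0 min
- share of target in target plus isomer of the product at 3.0 d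
- which of target and isomer of the product there is more of at 3.0 d

- amounts and yields of target count crystals too
- given per volume of solution although it is solid: crystals
- steps thought possible: starting material + free catalyst -> free catalyst + intermediate; partner + second catalyst + intermediate -> second catalyst + target; crystals <-> target; target <-> isomer of the product; partner + free catalyst -> spent catalyst

Begin with the end of the birch run. Its last 3 readings move within their scatter, so pool them. The resting share s, meaning target divided by target plus isomer of the product at equilibrium, reads 9.24%.

The first lag is the exchange between those two. Take the isomer's gain in birch between 1.33 h and 4.00 h, and set it against the mean net driving amount of target. The forward constant k then reads 0.960 h⁻¹. The relaxation time τ = (1−s)/k is then 0.946 h.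

The second lag is formation. The part of birch not yet target or isomer falls with a time constant T of 2.61 h, as read. The step forming target takes partner, so its rate falls as partner falls. This flask starts with half the partner of birch, so as a rough figure for the early hours I scale T to 5.22 h, which is longer than τ. Partner drops as the step runs, so T lengthens later and one figure can't serve the whole run.

Now read the ladder. At 8.0 min, earlier than τ, you have kinetic control. Target forms through intermediate, which starts from zero, so the rate of forming target climbs at first. For a rate climbing in step with time t, and while kt is small, isomer over target is kt/3 at any slope, so I commit to 95.9%. At 3.0 d, far beyond τ, I expect s, with the isomer ahead.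

The forecast gives 94% (88% to 98%) and 9.5% (8.5% to 12%), with isomer of the product ahead: “Less partner only slows formation”. Its early share stands below mine and its late share above mine.

The simulation gives 95.3% and 9.13%, with isomer of the product at 89.6% against target at 9.00%.

    starting material + free catalyst → free catalyst + intermediate (k = 24.0 M⁻¹ min⁻¹)
    partner + second catalyst + intermediate → second catalyst + target (k = 7.50 M⁻² min⁻¹)
    crystals ⇌ target, rate k3*(cs3 - [target]) while solid is left; crystals form when [target] > cs3 (solubility = 0.390 M, k = 0.930 min⁻¹)
    target ⇌ isomer of the product (K = 10.0, k = 0.0170 min⁻¹)
    partner + free catalyst → spent catalyst (k = 0.00590 M⁻¹ min⁻¹)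

In this flask target peaks at 15.8% of the charge after 0.0752 d, or 0.127 M, below the solubility of 0.39 M, and crystals stand at 0%. Now take the flask with 0.440 equiv of partner. It ends with partner at 0% and 56.2% still intermediate. Its isomer of the product stands at 39.8%, so s predicts 4.05% of target, and that flask holds 3.98%.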